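**Retrosynthetic overview**
1. Target 15 ⇒ chloromethylquinone 6 + C28 pentaenyne 14. The C1′–C2′ bond and the 3′-methyl are made together by Zr-carboalumination/Ni coupling on the unprotected quinone, which fixes 2′E.
2. Key bond type, used five times: the CH2–CH= junctions C5′–C6′, C9′–C10′, C13′–C14′, C17′–C18′ and C21′–C22′, each by Ni-catalysed decarboxylative radical alkenylation (alkyl radical from an in situ redox-active ester + E-alkenyl iodide). One unprotected C5 iodo-acid 8 is added per step and returns a free CO2H; the chain is capped with 13.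
3. Unit 8 comes from pent-4-ynoic acid by carboalumination/iodination, so the E geometry is set once and copied into the 6′, 10′, 14′ and 18′ alkenes.
4. Rings: the o-cresol carbocycle becomes the quinone ring (2-bromo-6-methylbenzoquinone). The benzo ring is formed second by a bromine-directed Diels–Alder reaction with (E)-piperylene and aromatisation; chloromethylation then gives 6.

Assumption: the target has no stereocentres, so "single enantiomer" is read as the single all-E (2′E,6′E,10′E,14′E,18′E) isomer.

**Route**

Step 1
Reactants: 1, o-cresol (2-methylphenol)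
Product: 2, 2,4-dibromo-6-methylphenol
Conditions: Br2 (2.05 equiv), AcOH, 10 °C → rt
Reagents that add atoms: bromine, BrBr
Why: Electrophilic aromatic bromination, with the OH group directing to its free ortho and para positions.

Step 2
Reactants: 2, 2,4-dibromo-6-methylphenol
Product: 3, 2-bromo-6-methylcyclohexa-2,5-diene-1,4-dione (2-bromo-6-methyl-1,4-benzoquinone)
Conditions: CrO3, 70% aq. AcOH, 60 °C
Reagents that add atoms: chromium trioxide / water as oxygen source, O=[Cr](=O)=O and O
Why: Chromic acid oxidation of a p-bromophenol to the p-quinone (oxidative debromination at the para carbon), leaving the ortho bromine in place.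

Step 3
Reactants: 3, 2-bromo-6-methyl-1,4-benzoquinone; 4, (3E)-penta-1,3-diene
Product: 5, 2,8-dimethylnaphthalene-1,4-dione
Conditions: 4 (3 equiv), PhMe, 60 °C, sealed tube; then Et3N (2 equiv), air, rt
Reagents that add atoms: none
Why: Bromine-directed Diels–Alder reaction at the electron-poor bromo-alkene, in which the more nucleophilic CH2 terminus of the diene bonds to the bromine-free C3 so the diene methyl ends up peri to the carbonyl flanked by the quinone methyl; Et3N then eliminates HBr and the dihydroquinone tautomerises and air-oxidises to the naphthoquinone.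

Step 4
Reactants: 5, 2,8-dimethylnaphthalene-1,4-dione
Product: 6, 2-(chloromethyl)-3,5-dimethylnaphthalene-1,4-dione
Conditions: 37% aq. CH2O, HCl (g), AcOH, rt
Reagents that add atoms: formaldehyde, C=O; hydrogen chloride, Cl
Why: Acid-mediated chloromethylation of the only quinonoid C–H, as in the known conversion of menadione to 2-chloromethyl-3-methyl-1,4-naphthoquinone; the benzo ring is deactivated.

Step 5
Reactants: 7, pent-4-ynoic acid
Product: 8, (4E)-5-iodo-4-methylpent-4-enoic acid
Conditions: Me3Al (3.5 equiv), Cp2ZrCl2 (0.3 equiv), CH2Cl2, 0 °C → rt; then I2, THF, −30 → 0 °C; aq. HCl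
Reagents that add atoms: trimethylaluminium, C[Al](C)C; iodine, II
Why: Negishi Zr-catalysed methylalumination (acid carried as its aluminium carboxylate) is a syn addition with Al on the terminal carbon, and iodinolysis with retention gives the E-alkenyl iodide.

Step 6
Reactants: 7, pent-4-ynoic acid; 8, (4E)-5-iodo-4-methylpent-4-enoic acid
Product: 9, (4E)-4-methylnon-4-en-8-ynoic acid
Conditions: 7 (1.5 equiv), NHPI (1.0 equiv per acid), DIC (0.95 equiv per acid), DMAP (cat.), THF, rt; then 8 (1.0 equiv), NiCl2·6H2O (10 mol%), 2,2′-bipyridine (10 mol%), AgNO3 (0.3 equiv), DMF, Mg(+)/RVC(−), constant current, rt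
Reagents that add atoms: none
Why: Ni-electrocatalytic decarboxylative alkenylation, in which single-electron reduction of the in situ NHPI ester expels CO2 to give the but-3-ynyl radical, which is captured at nickel after oxidative addition of 8 and reductively eliminated with retention of the E geometry, leaving the CO2H of 8 free.

Step 7
Reactants: 9, (4E)-4-methylnon-4-en-8-ynoic acid; 8
Product: 10, (4E,8E)-4,8-dimethyltrideca-4,8-dien-12-ynoic acid
Conditions: 9, NHPI (1.0 equiv), DIC (0.95 equiv), DMAP (cat.), THF, rt; then 8 (1.5 equiv), NiCl2·6H2O (10 mol%), bpy (10 mol%), AgNO3 (0.3 equiv), DMF, Mg(+)/RVC(−), rt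
Reagents that add atoms: none
Why: Same radical decarboxylative alkenylation; the primary homoallylic radical from 9 couples at the alkenyl carbon of 8 with retention, adding one E-configured C5 unit and regenerating a terminal CO2H.

Step 8
Reactants: 10; 8
Product: 11, (4E,8E,12E)-4,8,12-trimethylheptadeca-4,8,12-trien-16-ynoic acid
Conditions: as step 7
Reagents that add atoms: none
Why: Same radical decarboxylative alkenylation; the existing alkenes are not touched and the new one inherits the E geometry of 8.

Step 9
Reactants: 11; 8
Product: 12, (4E,8E,12E,16E)-4,8,12,16-tetramethylhenicosa-4,8,12,16-tetraen-20-ynoic acid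
Conditions: as step 7
Reagents that add atoms: none
Why: Same radical decarboxylative alkenylation; acid–base extraction separates each product acid from neutral radical by-products.

Step 10
Reactants: 12; 13, 1-bromo-2-methylprop-1-ene
Product: 14, (5E,9E,13E,17E)-6,10,14,18,22-pentamethyltricosa-5,9,13,17,21-pentaen-1-yne
Conditions: 12, NHPI (1.0 equiv), DIC (0.95 equiv), DMAP (cat.), THF, rt; then 13 (3 equiv), NiCl2·6H2O (10 mol%), bpy (10 mol%), AgNO3 (0.3 equiv), DMF, Mg(+)/RVC(−), rt
Reagents that add atoms: none
Why: Same radical decarboxylative alkenylation, here capping the chain with the isopropylidene terminus (no geometry at the new alkene).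

Step 11
Reactants: 14; 6, 2-(chloromethyl)-3,5-dimethylnaphthalene-1,4-dione
Product: 15, 2-[(2E,6E,10E,14E,18E)-3,7,11,15,19,23-hexamethyltetracosa-2,6,10,14,18,22-hexaen-1-yl]-3,5-dimethylnaphthalene-1,4-dione (target)
Conditions: Me3Al (2 equiv), Cp2ZrCl2 (0.25 equiv), ClCH2CH2Cl, rt; evaporate volatiles; THF, 6 (0.9 equiv), NiCl2(PPh3)2 (5 mol%)/n-BuLi (10 mol%), 0 °C → rt
Reagents that add atoms: trimethylaluminium, C[Al](C)C
Why: One-pot Negishi carboalumination / Ni(0)-catalysed alkenylalane–chloromethylquinone coupling (Lipshutz-type), where syn-methylalumination installs the 3′-methyl and fixes 2′E and the C1′–C2′ coupling retains that geometry on the unprotected quinone.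

**Compound list**
1 | o-cresol (2-methylphenol) | Cc1ccccc1O | starting material
2 | 2,4-dibromo-6-methylphenol | Cc1cc(Br)cc(Br)c1O | intermediate
3 | 2-bromo-6-methylcyclohexa-2,5-diene-1,4-dione | CC1=CC(=O)C=C(Br)C1=O | intermediate
4 | (3E)-penta-1,3-diene | C/C=C/C=C | starting material
5 | 2,8-dimethylnaphthalene-1,4-dione | CC1=CC(=O)c2cccc(C)c2C1=O | intermediate
6 | 2-(chloromethyl)-3,5-dimethylnaphthalene-1,4-dione | CC1=C(CCl)C(=O)c2cccc(C)c2C1=O | intermediate
7 | pent-4-ynoic acid | C#CCCC(=O)O | starting material
8 | (4E)-5-iodo-4-methylpent-4-enoic acid | OC(=O)CC/C(C)=C/I | intermediate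
9 | (4E)-4-methylnon-4-en-8-ynoic acid | C#CCC/C=C(\C)CCC(=O)O | intermediate
10 | (4E,8E)-4,8-dimethyltrideca-4,8-dien-12-ynoic acid | C#CCC/C=C(\C)CC/C=C(\C)CCC(=O)O | intermediate
11 | (4E,8E,12E)-4,8,12-trimethylheptadeca-4,8,12-trien-16-ynoic acid | C#CCC/C=C(\C)CC/C=C(\C)CC/C=C(\C)CCC(=O)O | intermediate
12 | (4E,8E,12E,16E)-4,8,12,16-tetramethylhenicosa-4,8,12,16-tetraen-20-ynoic acid | C#CCC/C=C(\C)CC/C=C(\C)CC/C=C(\C)CC/C=C(\C)CCC(=O)O | intermediate
13 | 1-bromo-2-methylprop-1-ene | CC(C)=CBr | starting material
14 | (5E,9E,13E,17E)-6,10,14,18,22-pentamethyltricosa-5,9,13,17,21-pentaen-1-yne | C#CCC/C=C(\C)CC/C=C(\C)CC/C=C(\C)CC/C=C(\C)CCC=C(C)C | intermediate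
15 | 2-[(2E,6E,10E,14E,18E)-3,7,11,15,19,23-hexamethyltetracosa-2,6,10,14,18,22-hexaen-1-yl]-3,5-dimethylnaphthalene-1,4-dione | CC(C)=CCC/C(C)=C/CC/C(C)=C/CC/C(C)=C/CC/C(C)=C/CC/C(C)=C/CC1=C(C)C(=O)c2c(C)cccc2C1=O | target

**Totals**
Total steps: 11.
Longest linear sequence: 7 (steps 5–11, from pent-4-ynoic acid); the quinone branch is 5 (steps 1–4, then 11).

**Three steps most likely to fail**
1. Step 6 and its repeats (steps 7–10). Five consecutive radical couplings carry a free CO2H and a free terminal alkyne, and reversible 3-exo closure of the homoallylic radicals could leak a little E/Z purity. Fallback: start from the TMS-protected alkyne and switch the homologation to homoallylzinc/Pd coupling with (E)-1,4-diiodo-2-methylbut-1-ene (chain alkyl iodide → alkylzinc, coupled selectively at the alkenyl iodide). This still adds one unit per step and ends in an alkyl iodide for the next cycle.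
2. Step 3. Piperylene is only weakly polarised and its methyl-bearing terminus must bond to the bromine-bearing carbon, so some of the 2,5-dimethyl regioisomer may form. Fallback: run the bromine-directed Diels–Alder with strongly polarised 1-acetoxybuta-1,3-diene to give 8-hydroxy-2-methyl-1,4-naphthoquinone, then convert to the aryl triflate and install the methyl by Pd-catalysed methylation.
3. Step 11. The alkenylalane may add to or reduce the quinone, and carboalumination gives a few percent of the regioisomer. Fallback: quench the alkenylalane with I2 to isolate the (E)-alkenyl iodide, join it by Ni-catalysed reductive cross-electrophile coupling to the 1,4-dimethoxy-protected benzylic chloride (from 5 by reductive methylation and chloromethylation), and finish with CAN oxidation.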